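This small charge, 5.0 × 10⁻⁴ M of first end groups with 1.00 equiv of second end groups at 60 °C, is the larch flask that I hand over to you at 12 min.

| setting | larch | oak | flask |
|---|---|---|---|
| first end groups | 5.0 × 10⁻⁴ M | 5.0 × 10⁻⁴ M | 5.0 × 10⁻⁴ M |
| second end groups | 1 equiv | 0.67 equiv | 1.00 equiv |
| temperature | 60 °C | 55 °C | 60 °C |
| remark | the very flask that is asked about, followed so far | run made earlier |  |
| time |  |  | 12 min |

| run | time / min | links / % | first end groups / % |
|---|---|---|---|
| larch | 0.500 | 11.2 | 2.0 |
| larch | 1.33 | 11.6 | 1.0 |
| larch | 3.00 | 11.9 | 1.0 |
| larch | 8.00 | 11.2 | 0.9 |
| oak | 0.667 | 7.1 | 32.2 |
| oak | 1.50 | 6.5 | 32.1 |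
| oak | 4.00 | 4.5 | 29.4 |
| oak | 8.00 | 2.4 | 27.5 |

(standard deviation of a reading: 0.3 percentage points)

- dawn: at 12 min take out 90% of the links then present, then wait 25 min
- midnight: at 12 min raise the temperature by 25 K, then wait 25 min
- noon: at 12 min add second end groups, 50.0% of the amount charged, then wait 25 min
- autumn: change nothing and wait 25 min more

- removed links is counted in
- the numbers in the tables scatter with a standard deviation of 0.3 percentage points
- additions bring no volume worth counting

* links, in percent of the first end groups first charged, at 12 min
* the option that brings most further links ("none" if no option brings more than 2 percentage points) (dawn / midnight / noon / autumn / none)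
* links present, with what was taken out counted in, in percent of the first end groups first charged, after dawn
* links present, with what was taken out counted in, in percent of the first end groups first charged, after noon

In the oak run the second end groups are the limiting reagent, and from first reading to last links fall by 4.7 percentage points and first end groups by 4.7 points, so the gap between them stands at 25 points at the first reading and 25 points at the last. In the later larch readings links stand above first end groups by 10.6% on average, and I carry this reading as the link floor, c(links) minus c(first end groups), the level links come to if c(first end groups) comes to zero while that difference holds.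

With 0.9% of first end groups still there, I expect about 11.5% of links when you come, slipping towards the floor, and those first end groups are less than the 2 points an option must bring, so leave the flask alone. Above all, add no second end groups: neither run was charged with them in excess, and I can give no figure for noon.

The forecast says 11.3% for the links at the hand-over, below my figure, none for the best option, as I do, 11.3% for dawn and 11.4% for noon, where I gave no figure, on the ground that “The larch flask is therefore finished”.

    first end groups + second end groups → links (k = 87.2 M⁻¹ s⁻¹, Ea = 41.0 kJ mol⁻¹)
    first end groups + second end groups → rings, rate k2*[first end groups] as long as [second end groups] is above zero (k = 0.116 s⁻¹, Ea = 83.0 kJ mol⁻¹)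
    first end groups + links → side product (k = 22.6 M⁻¹ s⁻¹, Ea = 53.0 kJ mol⁻¹)
    second end groups + links → over-reaction product (k = 74.4 M⁻¹ s⁻¹, Ea = 54.0 kJ mol⁻¹)
    (constants at 60 °C)

The flask gives 11.1%, none, 11.0% for dawn and 0% for noon. At 12.0 min links stand above first end groups by 10.5%, and at 120 min links stand at 10.5%. Taking one link off the floor for each spare second end group, noon's 50.0% brings the floor to −39 points, which is below zero. The neighbouring flask with 4.00 equiv of second end groups reckons below zero as well, and at 12.0 min it holds 0% of links and 54.7% of over-reaction product.

(The data come from a simulation on assumed constants; the scatter is artificial.)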